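**Plan**

1. Locants follow labdane numbering: C4 carries CH3 and the carboxyl carbon, C5 and C10 are the ring-fusion carbons (C10 with CH3), C6 carries OAc, C8 the exocyclic CH2, C9 the side chain C11–C15. Late cuts: acid ← methyl ester; OAc ← OTBS; C8=CH2, C14=C15 and C12=C13 ← Wittig reactions on a C8 ketone and a C12 aldehyde, i.e. a decalin diol.
2. With a C1=C2 double bond added, ring A is a cyclohexene. Its C4–C5 edge is an (E)-2-methyl-enoate dienophile and its C10–C1–C2–C3 arc is a diene with the angular methyl on the C10 terminus. Cutting C3–C4 and C5–C10 together opens both rings, and the ring B carbons C6–C9 remain as a four-carbon tether in an open-chain triene.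
3. The triene is cut at C1–C2 and C10–CH3 (alkyne carboalumination/vinylation), at C8–C9 (allenylindium addition of a propargylic mesylate to an aldehyde), at C6–C7 (asymmetric allylation) and at C4=C5 (Wittig).
4. Forward: two five-step fragments (aldehyde 7, mesylate 13) are joined and the diene is installed. One intramolecular Diels–Alder reaction then closes rings A and B together. Hydrogenation, side-chain and methylene construction, acetylation and ester cleavage follow.
5. Stereochemistry: C6 comes from a catalytic asymmetric allylation. C9 (and the transient C8 carbinol) comes from the (R)-mesylate made by asymmetric transfer hydrogenation. C4, C5 and C10 are set in the cycloaddition by the two E-alkene geometries and the C6/C9 tether stereocentres. C9 stays correctable, since it ends α to the C8 ketone and the wanted equatorial epimer is the stable one.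

Key step: step 14

Remark: the target SMILES is read as 4S,5S,6R,9R,10S, a trans-decalin with equatorial CO2H, equatorial OAc and equatorial side chain (axial CH3 at C4 and C10).

**Route**

Step 1
Reactants: 1 2,2-dimethoxyacetaldehyde; 2 methyl 2-(triphenyl-λ5-phosphanylidene)propanoate
Product: 3 methyl (2E)-4,4-dimethoxy-2-methylbut-2-enoate
Conditions: DCM, 25 °C
Reagents that add atoms: none
Why: Wittig olefination with an α-branched ester-stabilised ylide should give the trisubstituted enoate with E geometry (CO2Me trans to the acetal carbon), which later becomes the cis relation of H-5 and the carboxyl group.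

Step 2
Reactants: 3 methyl (2E)-4,4-dimethoxy-2-methylbut-2-enoate
Product: 4 methyl (2E)-2-methyl-4-oxobut-2-enoate
Conditions: 1 M HCl, acetone, 25 °C
Reagents that add atoms: water, O
Why: Acid-catalysed hydrolysis of an allylic dimethyl acetal; the E geometry (formyl trans to ester) is the thermodynamically preferred one and should persist.

Step 3
Reactants: 4 methyl (2E)-2-methyl-4-oxobut-2-enoate
Product: 5 methyl (2E,4R)-4-hydroxy-2-methylhepta-2,6-dienoate
Conditions: allyltributylstannane, (R)-BINOL (20 mol %), Ti(OiPr)4 (10 mol %), 4 Å molecular sieves, DCM, −20 °C; aqueous work-up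
Reagents that add atoms: allyltributylstannane, C=CC[Sn](CCCC)(CCCC)CCCC
Why: Keck asymmetric allylation, in which the BINOL–titanium Lewis acid should direct 1,2-allyl transfer to one face of the enal carbonyl, the (R)-ligand giving the (R)-carbinol by analogy with aryl and alkenyl aldehydes; this sets C6.

Step 4
Reactants: 5 methyl (2E,4R)-4-hydroxy-2-methylhepta-2,6-dienoate
Product: 6 methyl (2E,4R)-4-[(tert-butyldimethylsilyl)oxy]-2-methylhepta-2,6-dienoate
Conditions: TBSCl, imidazole, DMF, 25 °C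
Reagents that add atoms: tert-butyldimethylsilyl chloride, CC(C)(C)[Si](C)(C)Cl
Why: Standard silylation of a secondary allylic alcohol; the TBS ether is chosen to survive organoaluminium reagents, heat, hydrogenolysis and ylides.

Step 5
Reactants: 6 methyl (2E,4R)-4-[(tert-butyldimethylsilyl)oxy]-2-methylhepta-2,6-dienoate
Product: 7 methyl (2E,4R)-4-[(tert-butyldimethylsilyl)oxy]-2-methyl-6-oxohex-2-enoate
Conditions: OsO4 (2 mol %), NaIO4, 2,6-lutidine, dioxane/H2O, 25 °C
Reagents that add atoms: sodium periodate, [Na+].[O-]I(=O)(=O)=O; osmium tetroxide (catalytic oxygen carrier), O=[Os](=O)(=O)=O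
Why: Lemieux–Johnson cleavage should select the electron-rich monosubstituted alkene over the trisubstituted ester-conjugated one, and the lutidine buffer should keep the β-silyloxy aldehyde from eliminating.

Step 6
Reactants: 8 3-(benzyloxy)propanal
Product: 9 rac-5-(benzyloxy)-1-(trimethylsilyl)pent-1-yn-3-ol
Conditions: ethynyltrimethylsilane, n-BuLi, THF, −78 °C; then 8; H2O quench
Reagents that add atoms: ethynyltrimethylsilane, C#C[Si](C)(C)C
Why: 1,2-Addition of a lithium acetylide to an aldehyde.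

Step 7
Reactants: 9 rac-5-(benzyloxy)-1-(trimethylsilyl)pent-1-yn-3-ol
Product: 10 5-(benzyloxy)-1-(trimethylsilyl)pent-1-yn-3-one
Conditions: Dess–Martin periodinane, DCM, 25 °C
Reagents that add atoms: none
Why: Dess–Martin oxidation of a propargylic alcohol to the ynone.

Step 8
Reactants: 10 5-(benzyloxy)-1-(trimethylsilyl)pent-1-yn-3-one
Product: 11 (3R)-5-(benzyloxy)-1-(trimethylsilyl)pent-1-yn-3-ol
Conditions: RuCl[(R,R)-TsDPEN](p-cymene) (1 mol %), i-PrOH, 25 °C
Reagents that add atoms: none
Why: Noyori asymmetric transfer hydrogenation of an alkynyl ketone, in which the alkynyl group takes the role of the aryl group of aryl ketones, so that the (R,R)-catalyst should give the (R)-propargylic alcohol; this centre is later relayed to C9.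

Step 9
Reactants: 11 (3R)-5-(benzyloxy)-1-(trimethylsilyl)pent-1-yn-3-ol
Product: 12 (3R)-5-(benzyloxy)pent-1-yn-3-ol
Conditions: K2CO3 (cat.), MeOH, 25 °C
Reagents that add atoms: none
Why: Base-catalysed methanolysis of the alkynyl C–Si bond, which leaves the carbinol centre untouched.

Step 10
Reactants: 12 (3R)-5-(benzyloxy)pent-1-yn-3-ol
Product: 13 (3R)-5-(benzyloxy)pent-1-yn-3-yl methanesulfonate
Conditions: MsCl, Et3N, DCM, −78 °C
Reagents that add atoms: methanesulfonyl chloride, CS(=O)(=O)Cl
Why: O-Sulfonylation with retention at carbon gives the propargylic electrophile for the union.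

Step 11
Reactants: 7 methyl (2E,4R)-4-[(tert-butyldimethylsilyl)oxy]-2-methyl-6-oxohex-2-enoate; 13 (3R)-5-(benzyloxy)pent-1-yn-3-yl methanesulfonate
Product: 15 methyl (2E,4R,6R,7S)-9-(benzyloxy)-4-[(tert-butyldimethylsilyl)oxy]-7-ethynyl-6-hydroxy-2-methylnon-2-enoate, via allenylindium iodide mesylate 14 (not isolated)
Conditions: Pd(dppf)Cl2 (5 mol %), InI (1.5 equiv), THF/HMPA 3:1, 25 °C
Reagents that add atoms: none
Why: Marshall propargylation, in which anti SN2′ oxidative addition of zerovalent palladium, transmetallation to indium and syn SE2′ addition through a cyclic transition state should give the anti homopropargylic alcohol; C9 (S) is fixed by the mesylate with net inversion and C8 (R) by the anti preference.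

Step 12
Reactants: 15 methyl (2E,4R,6R,7S)-9-(benzyloxy)-4-[(tert-butyldimethylsilyl)oxy]-7-ethynyl-6-hydroxy-2-methylnon-2-enoate
Product: 16 methyl (2E,4R,6R,7S)-6,9-bis(benzyloxy)-4-[(tert-butyldimethylsilyl)oxy]-7-ethynyl-2-methylnon-2-enoate
Conditions: 2-(benzyloxy)-1-methylpyridinium trifluoromethanesulfonate, MgO, PhCF3, 83 °C
Reagents that add atoms: 2-(benzyloxy)-1-methylpyridinium trifluoromethanesulfonate, C[n+]1ccccc1OCc1ccccc1.[O-]S(=O)(=O)C(F)(F)F
Why: Neutral benzyl transfer from the 2-benzyloxypyridinium salt protects the C8 hydroxyl, which could otherwise add to the enoate (5-exo oxa-Michael), without touching TBS ether, alkyne or ester; the benzyl group leaves again in step 15 at no extra cost.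

Step 13
Reactants: 16 methyl (2E,4R,6R,7S)-6,9-bis(benzyloxy)-4-[(tert-butyldimethylsilyl)oxy]-7-ethynyl-2-methylnon-2-enoate
Product: 18 methyl (2E,4R,6R,7S,8E)-6-(benzyloxy)-7-[2-(benzyloxy)ethyl]-4-[(tert-butyldimethylsilyl)oxy]-2,8-dimethylundeca-2,8,10-trienoate, via alkenyldimethylalane 17 (not isolated)
Conditions: Me3Al (3 equiv), Cp2ZrCl2 (0.3 equiv), (CH2Cl)2, 0 to 25 °C; excess Me3Al removed in vacuo; then THF, vinyl bromide, Pd(PPh3)4 (5 mol %), ZnCl2 (10 mol %), 25 °C
Reagents that add atoms: trimethylaluminium, C[Al](C)C; vinyl bromide, C=CBr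
Why: Negishi zirconium-catalysed carboalumination (syn addition, methyl to the internal carbon) followed by palladium-catalysed coupling of the alkenylalane with retention should give the (E)-4-methyl-1,3-diene with the C10 methyl cis to the vinyl group; the conjugated α-branched methyl ester should only coordinate Me3Al at or below 25 °C.

Step 14
Reactants: 18 methyl (2E,4R,6R,7S,8E)-6-(benzyloxy)-7-[2-(benzyloxy)ethyl]-4-[(tert-butyldimethylsilyl)oxy]-2,8-dimethylundeca-2,8,10-trienoate
Product: 19 methyl (1S,4aS,5S,6R,8R,8aS)-6-(benzyloxy)-5-[2-(benzyloxy)ethyl]-8-[(tert-butyldimethylsilyl)oxy]-1,4a-dimethyl-1,2,4a,5,6,7,8,8a-octahydronaphthalene-1-carboxylate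
Conditions: toluene (0.01 M), BHT (0.1 equiv), sealed tube, 180 °C
Reagents that add atoms: none
Why: Concerted thermal [4+2] cycloaddition in which the (E)-4-methyl-1,3-diene C3=C2–C1=C10 adds suprafacially to the (E)-2-methyl-enoate C5=C4 through the four-carbon tether C6–C9; the closest known reaction type is the type 1 intramolecular Diels–Alder reaction of ester-terminated deca-2,7,9-trienoates to trans-fused octalins. Ring B (C5–C6–C7–C8–C9–C10) closes through the new C5–C10 bond as the tether ring in a chair-like array, and ring A (C10–C1–C2–C3–C4–C5) closes as the cyclohexene of the cycloaddition through the C5–C10 and C3–C4 bonds. C4 is set relative to C5 by the E geometry of the enoate (H-5 cis to CO2Me, so the 4-methyl group becomes axial and the ester equatorial), and C10 is set relative to C5 by the E geometry of C1=C10 together with the transition state that places the ester endo and the tether exo (angular methyl anti to H-5, trans ring fusion). The absolute sense is controlled by the C6 and C9 stereocentres of the tether, which hold the OTBS group and the benzyloxyethyl chain equatorial on the forming chair, the benzyloxy group at C8 being the only axial substituent. The step needs ester-endo (trans) over ester-exo (cis) closure and cycloaddition faster than the 1,5-hydrogen shift open to a diene with a methyl group cis to the vinyl unit; the secondary overlap of the conjugated ester, the equatorial tether substituents and the entropic advantage of a six-membered tether ring are what the substrate offers, and high dilution with BHT should keep intermolecular addition and polymerisation down.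

Step 15
Reactants: 19 methyl (1S,4aS,5S,6R,8R,8aS)-6-(benzyloxy)-5-[2-(benzyloxy)ethyl]-8-[(tert-butyldimethylsilyl)oxy]-1,4a-dimethyl-1,2,4a,5,6,7,8,8a-octahydronaphthalene-1-carboxylate
Product: 20 methyl (1S,4aS,5S,6R,8R,8aS)-8-[(tert-butyldimethylsilyl)oxy]-6-hydroxy-5-(2-hydroxyethyl)-1,4a-dimethyldecahydronaphthalene-1-carboxylate
Conditions: H2 (1 atm), Pd(OH)2/C, EtOAc/MeOH, 25 °C
Reagents that add atoms: none
Why: Heterogeneous hydrogenation should saturate the cis-disubstituted C1=C2 bond and hydrogenolyse both benzyl ethers in one operation, leaving TBS ether and methyl ester.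

Step 16
Reactants: 20 methyl (1S,4aS,5S,6R,8R,8aS)-8-[(tert-butyldimethylsilyl)oxy]-6-hydroxy-5-(2-hydroxyethyl)-1,4a-dimethyldecahydronaphthalene-1-carboxylate
Product: 21 methyl (1S,4aR,5S,8R,8aS)-8-[(tert-butyldimethylsilyl)oxy]-1,4a-dimethyl-6-oxo-5-(2-oxoethyl)decahydronaphthalene-1-carboxylate
Conditions: Dess–Martin periodinane (3 equiv), DCM, 25 °C
Reagents that add atoms: none
Why: Dess–Martin oxidation of the secondary C8 alcohol to the ketone and of the primary C12 alcohol to the aldehyde; C9 is now α to the ketone, and its equatorial (wanted) configuration is the thermodynamic one.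

Step 17
Reactants: 21 methyl (1S,4aR,5S,8R,8aS)-8-[(tert-butyldimethylsilyl)oxy]-1,4a-dimethyl-6-oxo-5-(2-oxoethyl)decahydronaphthalene-1-carboxylate
Product: 22 methyl (1S,4aR,5S,8R,8aS)-8-[(tert-butyldimethylsilyl)oxy]-1,4a-dimethyl-5-[(2E)-3-methyl-4-oxobut-2-en-1-yl]-6-oxodecahydronaphthalene-1-carboxylate
Conditions: 2-(triphenyl-λ5-phosphanylidene)propanal, toluene, 80 °C
Reagents that add atoms: 2-(triphenyl-λ5-phosphanylidene)propanal, CC(C=O)=P(c1ccccc1)(c1ccccc1)c1ccccc1
Why: Wittig reaction of the formyl-stabilised ylide, which reacts with the aldehyde but not with the hindered ketone and should give the (E)-2-methyl-enal, i.e. the E C12=C13 bond.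

Step 18
Reactants: 22 methyl (1S,4aR,5S,8R,8aS)-8-[(tert-butyldimethylsilyl)oxy]-1,4a-dimethyl-5-[(2E)-3-methyl-4-oxobut-2-en-1-yl]-6-oxodecahydronaphthalene-1-carboxylate
Product: 23 methyl (1S,4aS,5R,8R,8aS)-8-[(tert-butyldimethylsilyl)oxy]-1,4a-dimethyl-6-methylidene-5-[(2E)-3-methylpenta-2,4-dien-1-yl]decahydronaphthalene-1-carboxylate
Conditions: Ph3PCH3Br (6 equiv), KOtBu (5.5 equiv), THF, 0 to 40 °C
Reagents that add atoms: methyltriphenylphosphonium bromide, C[P+](c1ccccc1)(c1ccccc1)c1ccccc1.[Br-]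
Why: Twofold Wittig methylenation converts the enal into the terminal diene and the C8 ketone into the exocyclic methylene; the hindered ester is inert and C9 can only epimerise toward the equatorial isomer already present.

Step 19
Reactants: 23 methyl (1S,4aS,5R,8R,8aS)-8-[(tert-butyldimethylsilyl)oxy]-1,4a-dimethyl-6-methylidene-5-[(2E)-3-methylpenta-2,4-dien-1-yl]decahydronaphthalene-1-carboxylate
Product: 24 methyl (1S,4aS,5R,8R,8aS)-8-hydroxy-1,4a-dimethyl-6-methylidene-5-[(2E)-3-methylpenta-2,4-dien-1-yl]decahydronaphthalene-1-carboxylate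
Conditions: HF·pyridine, pyridine, THF, 0 to 25 °C
Reagents that add atoms: none
Why: Fluoride cleavage of the secondary TBS ether under pyridine-buffered, non-basic conditions, which should neither isomerise the alkenes nor generate an alkoxide that could lactonise onto the neighbouring ester.

Step 20
Reactants: 24 methyl (1S,4aS,5R,8R,8aS)-8-hydroxy-1,4a-dimethyl-6-methylidene-5-[(2E)-3-methylpenta-2,4-dien-1-yl]decahydronaphthalene-1-carboxylate
Product: 25 methyl (1S,4aS,5R,8R,8aS)-8-(acetyloxy)-1,4a-dimethyl-6-methylidene-5-[(2E)-3-methylpenta-2,4-dien-1-yl]decahydronaphthalene-1-carboxylate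
Conditions: Ac2O, DMAP (cat.), pyridine, 25 °C
Reagents that add atoms: acetic anhydride, CC(=O)OC(C)=O
Why: DMAP-catalysed acetylation of the equatorial secondary alcohol.

Step 21
Reactants: 25 methyl (1S,4aS,5R,8R,8aS)-8-(acetyloxy)-1,4a-dimethyl-6-methylidene-5-[(2E)-3-methylpenta-2,4-dien-1-yl]decahydronaphthalene-1-carboxylate
Product: 26 (1S,4aS,5R,8R,8aS)-8-(acetyloxy)-1,4a-dimethyl-6-methylidene-5-[(2E)-3-methylpenta-2,4-dien-1-yl]decahydronaphthalene-1-carboxylic acid (CNP0240327.3)
Conditions: n-PrSLi (5 equiv, from n-PrSH and n-BuLi), HMPA, 25 °C; then 1 M HCl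
Reagents that add atoms: none
Why: SN2 dealkylation at the methyl carbon of the α-quaternary methyl ester by thiolate, the classical method for resin-acid-type esters, which should spare the secondary acetate because acyl transfer from oxygen to sulfur is uphill and no hydroxide is present.

**Compound list**

1 | 2,2-dimethoxyacetaldehyde | COC(OC)C=O | starting material
2 | methyl 2-(triphenyl-λ5-phosphanylidene)propanoate | COC(=O)C(C)=P(c1ccccc1)(c1ccccc1)c1ccccc1 | starting material
3 | methyl (2E)-4,4-dimethoxy-2-methylbut-2-enoate | COC(=O)/C(C)=C/C(OC)OC | intermediate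
4 | methyl (2E)-2-methyl-4-oxobut-2-enoate | COC(=O)/C(C)=C/C=O | intermediate
5 | methyl (2E,4R)-4-hydroxy-2-methylhepta-2,6-dienoate | C=CC[C@@H](O)/C=C(\C)C(=O)OC | intermediate
6 | methyl (2E,4R)-4-[(tert-butyldimethylsilyl)oxy]-2-methylhepta-2,6-dienoate | C=CC[C@@H](O[Si](C)(C)C(C)(C)C)/C=C(\C)C(=O)OC | intermediate
7 | methyl (2E,4R)-4-[(tert-butyldimethylsilyl)oxy]-2-methyl-6-oxohex-2-enoate | O=CC[C@@H](O[Si](C)(C)C(C)(C)C)/C=C(\C)C(=O)OC | intermediate
8 | 3-(benzyloxy)propanal | O=CCCOCc1ccccc1 | starting material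
9 | rac-5-(benzyloxy)-1-(trimethylsilyl)pent-1-yn-3-ol | C[Si](C)(C)C#CC(O)CCOCc1ccccc1 | intermediate
10 | 5-(benzyloxy)-1-(trimethylsilyl)pent-1-yn-3-one | C[Si](C)(C)C#CC(=O)CCOCc1ccccc1 | intermediate
11 | (3R)-5-(benzyloxy)-1-(trimethylsilyl)pent-1-yn-3-ol | C[Si](C)(C)C#C[C@H](O)CCOCc1ccccc1 | intermediate
12 | (3R)-5-(benzyloxy)pent-1-yn-3-ol | C#C[C@H](O)CCOCc1ccccc1 | intermediate
13 | (3R)-5-(benzyloxy)pent-1-yn-3-yl methanesulfonate | C#C[C@H](OS(C)(=O)=O)CCOCc1ccccc1 | intermediate
14 | [5-(benzyloxy)penta-1,2-dien-1-yl]indium iodide methanesulfonate (axially chiral allene from anti SN2′ attack; not isolated) | I[In](OS(C)(=O)=O)C([H])=[C@@]=C([H])CCOCc1ccccc1 | intermediate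
15 | methyl (2E,4R,6R,7S)-9-(benzyloxy)-4-[(tert-butyldimethylsilyl)oxy]-7-ethynyl-6-hydroxy-2-methylnon-2-enoate | C#C[C@H](CCOCc1ccccc1)[C@H](O)C[C@@H](O[Si](C)(C)C(C)(C)C)/C=C(\C)C(=O)OC | intermediate
16 | methyl (2E,4R,6R,7S)-6,9-bis(benzyloxy)-4-[(tert-butyldimethylsilyl)oxy]-7-ethynyl-2-methylnon-2-enoate | C#C[C@H](CCOCc1ccccc1)[C@H](OCc1ccccc1)C[C@@H](O[Si](C)(C)C(C)(C)C)/C=C(\C)C(=O)OC | intermediate
17 | (E)-alkenyldimethylalane from syn methylalumination of 16 (Al on the terminal carbon, cis to the new methyl; not isolated) | C[Al](C)/C=C(\C)[C@H](CCOCc1ccccc1)[C@H](OCc1ccccc1)C[C@@H](O[Si](C)(C)C(C)(C)C)/C=C(\C)C(=O)OC | intermediate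
18 | methyl (2E,4R,6R,7S,8E)-6-(benzyloxy)-7-[2-(benzyloxy)ethyl]-4-[(tert-butyldimethylsilyl)oxy]-2,8-dimethylundeca-2,8,10-trienoate | C=C/C=C(\C)[C@H](CCOCc1ccccc1)[C@H](OCc1ccccc1)C[C@@H](O[Si](C)(C)C(C)(C)C)/C=C(\C)C(=O)OC | intermediate
19 | methyl (1S,4aS,5S,6R,8R,8aS)-6-(benzyloxy)-5-[2-(benzyloxy)ethyl]-8-[(tert-butyldimethylsilyl)oxy]-1,4a-dimethyl-1,2,4a,5,6,7,8,8a-octahydronaphthalene-1-carboxylate | O(Cc1ccccc1)CC[C@@H]1[C@H](OCc3ccccc3)C[C@@H](O[Si](C)(C)C(C)(C)C)[C@H]2[C@@]1(C)C=CC[C@]2(C)C(=O)OC | intermediate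
20 | methyl (1S,4aS,5S,6R,8R,8aS)-8-[(tert-butyldimethylsilyl)oxy]-6-hydroxy-5-(2-hydroxyethyl)-1,4a-dimethyldecahydronaphthalene-1-carboxylate | OCC[C@@H]1[C@H](O)C[C@@H](O[Si](C)(C)C(C)(C)C)[C@H]2[C@@]1(C)CCC[C@]2(C)C(=O)OC | intermediate
21 | methyl (1S,4aR,5S,8R,8aS)-8-[(tert-butyldimethylsilyl)oxy]-1,4a-dimethyl-6-oxo-5-(2-oxoethyl)decahydronaphthalene-1-carboxylate | O=CC[C@@H]1C(=O)C[C@@H](O[Si](C)(C)C(C)(C)C)[C@H]2[C@@]1(C)CCC[C@]2(C)C(=O)OC | intermediate
22 | methyl (1S,4aR,5S,8R,8aS)-8-[(tert-butyldimethylsilyl)oxy]-1,4a-dimethyl-5-[(2E)-3-methyl-4-oxobut-2-en-1-yl]-6-oxodecahydronaphthalene-1-carboxylate | O=C/C(C)=C/C[C@@H]1C(=O)C[C@@H](O[Si](C)(C)C(C)(C)C)[C@H]2[C@@]1(C)CCC[C@]2(C)C(=O)OC | intermediate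
23 | methyl (1S,4aS,5R,8R,8aS)-8-[(tert-butyldimethylsilyl)oxy]-1,4a-dimethyl-6-methylidene-5-[(2E)-3-methylpenta-2,4-dien-1-yl]decahydronaphthalene-1-carboxylate | C=C/C(C)=C/C[C@@H]1C(=C)C[C@@H](O[Si](C)(C)C(C)(C)C)[C@H]2[C@@]1(C)CCC[C@]2(C)C(=O)OC | intermediate
24 | methyl (1S,4aS,5R,8R,8aS)-8-hydroxy-1,4a-dimethyl-6-methylidene-5-[(2E)-3-methylpenta-2,4-dien-1-yl]decahydronaphthalene-1-carboxylate | C=C/C(C)=C/C[C@@H]1C(=C)C[C@@H](O)[C@H]2[C@@]1(C)CCC[C@]2(C)C(=O)OC | intermediate
25 | methyl (1S,4aS,5R,8R,8aS)-8-(acetyloxy)-1,4a-dimethyl-6-methylidene-5-[(2E)-3-methylpenta-2,4-dien-1-yl]decahydronaphthalene-1-carboxylate | C=C/C(C)=C/C[C@@H]1C(=C)C[C@@H](OC(C)=O)[C@H]2[C@@]1(C)CCC[C@]2(C)C(=O)OC | intermediate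
26 | (1S,4aS,5R,8R,8aS)-8-(acetyloxy)-1,4a-dimethyl-6-methylidene-5-[(2E)-3-methylpenta-2,4-dien-1-yl]decahydronaphthalene-1-carboxylic acid | C=C/C(C)=C/C[C@@H]1C(=C)C[C@@H](OC(C)=O)[C@H]2[C@@]1(C)CCC[C@]2(C)C(=O)O | target

**Count and risks**

Total step count: 21. Longest linear sequence: 16 steps (steps 1–5 then 11–21; equally steps 6–10 then 11–21).

Steps most likely to fail:

1. Step 14. The cycloaddition may be too slow at the hindered, Z-methylated diene terminus, so that the 1,5-hydrogen shift of the diene or the ester-exo (cis-fused) closure takes over. Fallback (Lewis-acid-promoted cycloaddition at the aldehyde oxidation level): setting out from 18, DIBAL reduction (toluene, −78 °C) should give the trienyl allylic alcohol F1, and MnO2 (DCM) the trienal F2. Me2AlCl (DCM, −78 to −20 °C) should then drive the formyl-endo, trans-selective cycloaddition to the octalin carbaldehyde F3. Pinnick oxidation (NaClO2, NaH2PO4, 2-methyl-2-butene) to the octalin carboxylic acid F4 and esterification with (trimethylsilyl)diazomethane bring the route back at 19.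

2. Step 13. Trimethylaluminium may attack the conjugated methyl ester (acyl substitution or conjugate methyl transfer) in competition with carbometalation of the branched alkyne. Fallback (carbometalation at the carboxylate stage): setting out from 16, LiOH (THF/MeOH/H2O) should give the enynoic acid F5, whose dimethylaluminium carboxylate is inert to Me3Al at 25 °C. The same carboalumination and vinyl coupling should then give the trienoic acid F6, and (trimethylsilyl)diazomethane brings the route back at 18.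

3. Step 18. The basic ylide may enolise the hindered C8 ketone instead of adding to it, with β-elimination of the C6 silyloxy group or incomplete methylenation. Fallback (Peterson olefination): setting out from 22, Me3SiCH2Li/CeCl3 (THF, −78 °C), a non-basic nucleophile, should add to both carbonyl groups to give the bis(β-hydroxysilane) F7 (epimers at the two new carbinol carbons). KH (THF, 0 °C) should then eliminate trimethylsilanolate twice and bring the route back at 23.

**Further compounds**

F1 | step 14 | (2E,4R,6R,7S,8E)-6-(benzyloxy)-7-[2-(benzyloxy)ethyl]-4-[(tert-butyldimethylsilyl)oxy]-2,8-dimethylundeca-2,8,10-trien-1-ol | C=C/C=C(\C)[C@H](CCOCc1ccccc1)[C@H](OCc1ccccc1)C[C@@H](O[Si](C)(C)C(C)(C)C)/C=C(\C)CO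
F2 | step 14 | (2E,4R,6R,7S,8E)-6-(benzyloxy)-7-[2-(benzyloxy)ethyl]-4-[(tert-butyldimethylsilyl)oxy]-2,8-dimethylundeca-2,8,10-trienal | C=C/C=C(\C)[C@H](CCOCc1ccccc1)[C@H](OCc1ccccc1)C[C@@H](O[Si](C)(C)C(C)(C)C)/C=C(\C)C=O
F3 | step 14 | (1S,4aS,5S,6R,8R,8aS)-6-(benzyloxy)-5-[2-(benzyloxy)ethyl]-8-[(tert-butyldimethylsilyl)oxy]-1,4a-dimethyl-1,2,4a,5,6,7,8,8a-octahydronaphthalene-1-carbaldehyde | O(Cc1ccccc1)CC[C@@H]1[C@H](OCc3ccccc3)C[C@@H](O[Si](C)(C)C(C)(C)C)[C@H]2[C@@]1(C)C=CC[C@]2(C)C=O
F4 | step 14 | (1S,4aS,5S,6R,8R,8aS)-6-(benzyloxy)-5-[2-(benzyloxy)ethyl]-8-[(tert-butyldimethylsilyl)oxy]-1,4a-dimethyl-1,2,4a,5,6,7,8,8a-octahydronaphthalene-1-carboxylic acid | O(Cc1ccccc1)CC[C@@H]1[C@H](OCc3ccccc3)C[C@@H](O[Si](C)(C)C(C)(C)C)[C@H]2[C@@]1(C)C=CC[C@]2(C)C(=O)O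
F5 | step 13 | (2E,4R,6R,7S)-6,9-bis(benzyloxy)-4-[(tert-butyldimethylsilyl)oxy]-7-ethynyl-2-methylnon-2-enoic acid | C#C[C@H](CCOCc1ccccc1)[C@H](OCc1ccccc1)C[C@@H](O[Si](C)(C)C(C)(C)C)/C=C(\C)C(=O)O
F6 | step 13 | (2E,4R,6R,7S,8E)-6-(benzyloxy)-7-[2-(benzyloxy)ethyl]-4-[(tert-butyldimethylsilyl)oxy]-2,8-dimethylundeca-2,8,10-trienoic acid | C=C/C=C(\C)[C@H](CCOCc1ccccc1)[C@H](OCc1ccccc1)C[C@@H](O[Si](C)(C)C(C)(C)C)/C=C(\C)C(=O)O
F7 | step 18 | methyl (1S,4aR,5S,8R,8aS)-8-[(tert-butyldimethylsilyl)oxy]-6-hydroxy-5-[(2E)-4-hydroxy-3-methyl-5-(trimethylsilyl)pent-2-en-1-yl]-1,4a-dimethyl-6-[(trimethylsilyl)methyl]decahydronaphthalene-1-carboxylate (epimers at both new carbinol carbons) | C[Si](C)(C)CC(O)/C(C)=C/C[C@@H]1C(O)(C[Si](C)(C)C)C[C@@H](O[Si](C)(C)C(C)(C)C)[C@H]2[C@@]1(C)CCC[C@]2(C)C(=O)OC
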